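**Strategy**

The plan cuts the C4–C3 bond of the dihydropyranone ring C, the junction between the aryl ketone carbon on ring A and the carbinol carbon. The precursor is an open aryl ether: ring A bears an acylsilane ortho to O1, and the O1-bound benzylic carbon C2, already R, carries a formyl group. Blue light converts the acylsilane into a nucleophilic siloxycarbene, an acyl-anion equivalent at C4, that adds to the aldehyde carbon; silyl transfer then delivers the C4 ketone, the C3 oxygen and the C3 stereocentre as ring C closes. The step exploits the acyloin unit C4(=O)–C3(OH) and runs without base, sparing the labile C2 centre and the prenyl group.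

Key step: step 11

Remark: compounds 13, 14 and 15 are mixtures of the two epimers at the silicon-bearing carbinol carbon. That centre becomes the acylsilane carbonyl in step 10, so only C2 is drawn with configuration.

**Route**

Step 1
Reactants: 1 2-methylbut-3-en-2-ol
Product: 3 tert-butyl 2-methylbut-3-en-2-yl carbonate, via lithium 2-methylbut-3-en-2-olate 2 (not isolated)
Conditions: n-BuLi, THF, 0 °C; then Boc2O, 0 °C to rt; H2O
Reagents that add atoms: di-tert-butyl dicarbonate (Boc2O), CC(C)(C)OC(=O)OC(=O)OC(C)(C)C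
Why: O-acylation of the tertiary lithium alkoxide by Boc2O (carbonate formation); the expelled tert-butyl carbonate loses CO2.

Step 2
Reactants: 4 2-hydroxy-4,6-dimethoxybenzaldehyde; 3 tert-butyl 2-methylbut-3-en-2-yl carbonate
Product: 5 2-[(2-methylbut-3-en-2-yl)oxy]-4,6-dimethoxybenzaldehyde
Conditions: Pd(PPh3)4 (2 mol%), THF, 0 °C to rt
Reagents that add atoms: none
Why: Tsuji–Trost O-allylation: zerovalent palladium ionises carbonate 3 with loss of CO2, the tert-butoxide formed deprotonates the phenol, and the phenoxide attacks the more substituted terminus of the 1,1-dimethylallyl palladium cation to give the tertiary ether under kinetic control.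

Step 3
Reactants: 5 2-[(2-methylbut-3-en-2-yl)oxy]-4,6-dimethoxybenzaldehyde
Product: 6 2-hydroxy-4,6-dimethoxy-3-(3-methylbut-2-en-1-yl)benzaldehyde
Conditions: PhMe, 120 °C, sealed tube
Reagents that add atoms: none
Why: Aromatic Claisen rearrangement: the [3,3] shift delivers the allyl unit with allylic transposition (1,1-dimethylallyl becomes prenyl) to C3, the only ortho carbon that carries hydrogen, and tautomerisation restores the hydrogen-bonded phenol.

Step 4
Reactants: 7 4-bromo-2-methoxyphenol
Product: 8 4-bromo-2-methoxy-1-(methoxymethoxy)benzene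
Conditions: MOMCl, iPr2NEt, CH2Cl2, 0 °C to rt
Reagents that add atoms: chloromethyl methyl ether (MOMCl), COCCl
Why: O-alkylation of the phenol at the chloromethyl carbon (SN2) gives the MOM acetal, which masks the acidic OH for the organolithium step and the Mitsunobu coupling.

Step 5
Reactants: 8 4-bromo-2-methoxy-1-(methoxymethoxy)benzene
Product: 10 methyl 2-[3-methoxy-4-(methoxymethoxy)phenyl]-2-oxoacetate, via aryllithium 9 (not isolated)
Conditions: n-BuLi, THF, −78 °C; then cannulated into dimethyl oxalate (3 equiv), THF, −78 °C; H2O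
Reagents that add atoms: dimethyl oxalate, COC(=O)C(=O)OC
Why: Bromine–lithium exchange is faster than ortho-lithiation at −78 °C, and inverse addition of aryllithium 9 to excess oxalate diester stops at the α-keto ester (acylation of an organolithium).

Step 6
Reactants: 10 methyl 2-[3-methoxy-4-(methoxymethoxy)phenyl]-2-oxoacetate
Product: 11 methyl (S)-2-hydroxy-2-[3-methoxy-4-(methoxymethoxy)phenyl]acetate
Conditions: RuCl(p-cymene)[(R,R)-TsDPEN] (1 mol%), HCO2H/Et3N (5:2), DMF, rt
Reagents that add atoms: none
Why: Noyori asymmetric transfer hydrogenation: hydride and proton are delivered together from the ruthenium hydride–amine complex to one face of the aryl ketone, fixed by the CH–π contact between the aryl ring and the cymene ligand; the (R,R) ligand is the one expected to give the (S) carbinol, to be confirmed by the optical rotation of 11.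

Step 7
Reactants: 6 2-hydroxy-4,6-dimethoxy-3-(3-methylbut-2-en-1-yl)benzaldehyde; 11 methyl (S)-2-hydroxy-2-[3-methoxy-4-(methoxymethoxy)phenyl]acetate
Product: 12 methyl (R)-2-[2-formyl-3,5-dimethoxy-6-(3-methylbut-2-en-1-yl)phenoxy]-2-[3-methoxy-4-(methoxymethoxy)phenyl]acetate
Conditions: PPh3, DIAD, THF, 0 °C to rt
Reagents that add atoms: none
Why: Mitsunobu etherification: the acidic salicylaldehyde phenol displaces the alkoxyphosphonium ion of 11 by SN2 with inversion, (S) to (R), and the adjacent ester disfavours ionisation of the benzylic centre.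

Step 8
Reactants: 12 methyl (R)-2-[2-formyl-3,5-dimethoxy-6-(3-methylbut-2-en-1-yl)phenoxy]-2-[3-methoxy-4-(methoxymethoxy)phenyl]acetate
Product: 14 methyl (2R)-2-{2-[hydroxy(dimethylphenylsilyl)methyl]-3,5-dimethoxy-6-(3-methylbut-2-en-1-yl)phenoxy}-2-[3-methoxy-4-(methoxymethoxy)phenyl]acetate, via O-boryl silyl carbinol 13 (not isolated)
Conditions: PhMe2Si–Bpin (1.3 equiv), chloro[1,3-bis(2,6-diisopropylphenyl)imidazol-2-ylidene]copper, (IPr)CuCl (5 mol%), NaOtBu (5 mol%), THF, 0 °C to rt; then H2O
Reagents that add atoms: 2-(dimethylphenylsilyl)-4,4,5,5-tetramethyl-1,3,2-dioxaborolane (PhMe2Si–Bpin), C[Si](C)(c1ccccc1)B1OC(C)(C)C(C)(C)O1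
Why: Copper-catalysed 1,2-addition of a silyl nucleophile to an aldehyde: the monovalent copper alkoxide exchanges with the Si–B reagent to give Cu–SiMe2Ph, which adds only to the formyl group, and the copper alkoxide is borylated to 13 with turnover, so no free base reaches the ester α-centre; the new carbinol centre is uncontrolled and is erased in step 10.

Step 9
Reactants: 14 methyl (2R)-2-{2-[hydroxy(dimethylphenylsilyl)methyl]-3,5-dimethoxy-6-(3-methylbut-2-en-1-yl)phenoxy}-2-[3-methoxy-4-(methoxymethoxy)phenyl]acetate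
Product: 15 (2R)-2-{2-[hydroxy(dimethylphenylsilyl)methyl]-3,5-dimethoxy-6-(3-methylbut-2-en-1-yl)phenoxy}-2-[3-methoxy-4-(methoxymethoxy)phenyl]ethan-1-ol
Conditions: iBu2AlH (5 equiv), CH2Cl2, −78 to 0 °C; aq. potassium sodium tartrate
Reagents that add atoms: none
Why: Hydride reduction of the ester to the primary alcohol by a non-basic aluminium hydride, whose aluminium alkoxides should neither trigger Brook rearrangement of the α-silyl carbinol nor enolise C2, and which leaves the MOM acetal and the alkene intact.

Step 10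
Reactants: 15 (2R)-2-{2-[hydroxy(dimethylphenylsilyl)methyl]-3,5-dimethoxy-6-(3-methylbut-2-en-1-yl)phenoxy}-2-[3-methoxy-4-(methoxymethoxy)phenyl]ethan-1-ol
Product: 16 (2R)-2-{2-[(dimethylphenylsilyl)carbonyl]-3,5-dimethoxy-6-(3-methylbut-2-en-1-yl)phenoxy}-2-[3-methoxy-4-(methoxymethoxy)phenyl]acetaldehyde
Conditions: Dess–Martin periodinane (3 equiv), NaHCO3, CH2Cl2, 0 °C to rt, in the dark; used crude at once
Reagents that add atoms: none
Why: Dess–Martin oxidation of both carbinols in one operation: the α-hydroxysilane gives the acylsilane and the primary alcohol gives the α-aryloxy aldehyde under buffered, near-neutral conditions that avoid enolisation at C2.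

Step 11
Reactants: 16 (2R)-2-{2-[(dimethylphenylsilyl)carbonyl]-3,5-dimethoxy-6-(3-methylbut-2-en-1-yl)phenoxy}-2-[3-methoxy-4-(methoxymethoxy)phenyl]acetaldehyde
Product: 18 (2R,3R)-3-[dimethyl(phenyl)silyloxy]-5,7-dimethoxy-2-[3-methoxy-4-(methoxymethoxy)phenyl]-8-(3-methylbut-2-en-1-yl)chroman-4-one, via siloxycarbene 17 (not isolated)
Conditions: LEDs (405–427 nm), dry degassed PhH (0.01 M), rt
Reagents that add atoms: none
Why: Excitation of the aroylsilane n–π* band triggers a 1,2-silyl shift from carbon to oxygen (photo-Brook rearrangement) to the singlet siloxycarbene 17, a neutral acyl-anion equivalent at C4, which adds to the tethered aldehyde carbon C3; 1,4-silyl transfer from the oxocarbenium oxygen to the new alkoxide then releases the C4 ketone and the C3 silyl ether. The closest known reaction types are the light-induced addition of siloxycarbenes to aldehydes and the cyanide-catalysed cross silyl benzoin reaction of acylsilanes. Ring C closes in a 6-exo-trig mode (carbene carbon onto an exocyclic C=O). The new C3 centre is controlled by the existing C2 centre: in the half-chair transition state the C2 aryl group is pseudo-equatorial and the aldehyde C=O lies anti to the C2–O1 bond (dipole-minimised), which places the C3 oxygen equatorial and should give the 2,3-trans (2R,3R) isomer, which is also the thermodynamically preferred one. The step needs chemoselectivity and retention at the enolisable C2 centre: only the acylsilane absorbs at this wavelength and carbene generation is regiospecific, so the reversed acyloin cannot form, while the absence of base, acid or catalyst and the fast intramolecular capture protect C2; the prenyl group is remote from the carbene and the methyl and MOM ethers offer no O–H bond for insertion.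

Step 12
Reactants: 18 (2R,3R)-3-[dimethyl(phenyl)silyloxy]-5,7-dimethoxy-2-[3-methoxy-4-(methoxymethoxy)phenyl]-8-(3-methylbut-2-en-1-yl)chroman-4-one
Product: 19 (2R,3R)-3,5-dihydroxy-2-(4-hydroxy-3-methoxyphenyl)-7-methoxy-8-(3-methylbut-2-en-1-yl)chroman-4-one
Conditions: BCl3 (5 equiv), CH2Cl2, −78 to −20 °C; then MeOH, −78 °C to rt
Reagents that add atoms: none
Why: Chelation-controlled Lewis-acid demethylation: BCl3 binds the C4 carbonyl and the peri C5 methoxy oxygen in a six-membered chelate so that chloride cleaves only this methyl ether, while the MOM acetal and the labile silyl ether fall to the same reagent and the methanol quench; low temperature should keep the prenyl alkene and the other two methyl ethers intact, and C2 and C3 are not touched.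

**Compound list**

1 | 2-methylbut-3-en-2-ol | C=CC(C)(C)O | starting material
2 | lithium 2-methylbut-3-en-2-olate | [Li+].[O-]C(C)(C)C=C | intermediate
3 | tert-butyl 2-methylbut-3-en-2-yl carbonate | C=CC(C)(C)OC(=O)OC(C)(C)C | intermediate
4 | 2-hydroxy-4,6-dimethoxybenzaldehyde | O=Cc1c(O)cc(OC)cc1OC | starting material
5 | 2-[(2-methylbut-3-en-2-yl)oxy]-4,6-dimethoxybenzaldehyde | O=Cc1c(OC(C)(C)C=C)cc(OC)cc1OC | intermediate
6 | 2-hydroxy-4,6-dimethoxy-3-(3-methylbut-2-en-1-yl)benzaldehyde | O=Cc1c(O)c(CC=C(C)C)c(OC)cc1OC | intermediate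
7 | 4-bromo-2-methoxyphenol | COc1cc(Br)ccc1O | starting material
8 | 4-bromo-2-methoxy-1-(methoxymethoxy)benzene | COCOc1ccc(Br)cc1OC | intermediate
9 | [3-methoxy-4-(methoxymethoxy)phenyl]lithium | [Li]c1ccc(OCOC)c(OC)c1 | intermediate
10 | methyl 2-[3-methoxy-4-(methoxymethoxy)phenyl]-2-oxoacetate | COCOc1ccc(C(=O)C(=O)OC)cc1OC | intermediate
11 | methyl (S)-2-hydroxy-2-[3-methoxy-4-(methoxymethoxy)phenyl]acetate | COC(=O)[C@@H](O)c1ccc(OCOC)c(OC)c1 | intermediate
12 | methyl (R)-2-[2-formyl-3,5-dimethoxy-6-(3-methylbut-2-en-1-yl)phenoxy]-2-[3-methoxy-4-(methoxymethoxy)phenyl]acetate | COC(=O)[C@H](Oc1c(C=O)c(OC)cc(OC)c1CC=C(C)C)c1ccc(OCOC)c(OC)c1 | intermediate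
13 | O-(pinacolboryl) derivative of 14 (epimers at the silyl carbinol carbon) | COC(=O)[C@H](Oc1c(C(OB2OC(C)(C)C(C)(C)O2)[Si](C)(C)c2ccccc2)c(OC)cc(OC)c1CC=C(C)C)c1ccc(OCOC)c(OC)c1 | intermediate
14 | methyl (2R)-2-{2-[hydroxy(dimethylphenylsilyl)methyl]-3,5-dimethoxy-6-(3-methylbut-2-en-1-yl)phenoxy}-2-[3-methoxy-4-(methoxymethoxy)phenyl]acetate | COC(=O)[C@H](Oc1c(C(O)[Si](C)(C)c2ccccc2)c(OC)cc(OC)c1CC=C(C)C)c1ccc(OCOC)c(OC)c1 | intermediate
15 | (2R)-2-{2-[hydroxy(dimethylphenylsilyl)methyl]-3,5-dimethoxy-6-(3-methylbut-2-en-1-yl)phenoxy}-2-[3-methoxy-4-(methoxymethoxy)phenyl]ethan-1-ol | OC[C@H](Oc1c(C(O)[Si](C)(C)c2ccccc2)c(OC)cc(OC)c1CC=C(C)C)c1ccc(OCOC)c(OC)c1 | intermediate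
16 | (2R)-2-{2-[(dimethylphenylsilyl)carbonyl]-3,5-dimethoxy-6-(3-methylbut-2-en-1-yl)phenoxy}-2-[3-methoxy-4-(methoxymethoxy)phenyl]acetaldehyde | O=C[C@H](Oc1c(C(=O)[Si](C)(C)c2ccccc2)c(OC)cc(OC)c1CC=C(C)C)c1ccc(OCOC)c(OC)c1 | intermediate
17 | siloxycarbene from 16 (carbene carbon on ring A, bearing the O–SiMe2Ph group) | O=C[C@H](Oc1c([C]O[Si](C)(C)c2ccccc2)c(OC)cc(OC)c1CC=C(C)C)c1ccc(OCOC)c(OC)c1 | intermediate
18 | (2R,3R)-3-[dimethyl(phenyl)silyloxy]-5,7-dimethoxy-2-[3-methoxy-4-(methoxymethoxy)phenyl]-8-(3-methylbut-2-en-1-yl)chroman-4-one | COc1cc([C@H]2Oc3c(CC=C(C)C)c(OC)cc(OC)c3C(=O)[C@@H]2O[Si](C)(C)c2ccccc2)ccc1OCOC | intermediate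
19 | (2R,3R)-3,5-dihydroxy-2-(4-hydroxy-3-methoxyphenyl)-7-methoxy-8-(3-methylbut-2-en-1-yl)chroman-4-one | COc1cc([C@H]2Oc3c(CC=C(C)C)c(OC)cc(O)c3C(=O)[C@@H]2O)ccc1O | target

**Step count**

Total steps: 12. Longest linear sequence: 9 steps (7 → 8 → 10 → 11 → 12 → 14 → 15 → 16 → 18 → 19; the branch from 1 is equally long).

**Steps most likely to fail**

Step 11. The siloxycarbene may return to the acylsilane, or take the acidic hydrogen at C2, faster than it adds to the aldehyde; the aldehyde may also lose configuration at C2 before capture. The fallback sets out from 12 and closes the same C3–C4 bond by a ketyl route. iBu2AlH in excess reduces both the formyl and the ester group to the diol F1. Dess–Martin periodinane gives the dialdehyde F2. SmI2 in THF at −78 °C couples the aromatic ketyl with the aliphatic aldehyde (intramolecular pinacol coupling) to the 2,3-trans-3,4-cis diol F3. MnO2 in CH2Cl2 oxidises only the benzylic C4 carbinol to the hydroxy ketone F4. BCl3 as in step 12 then cleaves the C5 methyl ether and the MOM group, and the fallback comes back to the route at 19.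

Step 7. The phenol oxygen is shielded by the formyl and prenyl groups and is hydrogen-bonded, so the Mitsunobu coupling may stall, and partial ionisation could erode the inversion. The fallback sets out from 10 (with 6) and makes the same C–O bond by carbene insertion. Condensation of 10 with tosylhydrazide gives the tosylhydrazone F5, and DBU converts it into the diazo ester F6. Asymmetric O–H insertion of F6 into phenol 6, catalysed by PdCl2(PhCN)2 with a chiral spiro bis(oxazoline) ligand and NaB[3,5-(CF3)2C6H3]4 in CHCl3, should give the (R) ether, and the fallback comes back to the route at 12.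

Step 12. HCl may add to the prenyl alkene, or the alkene may cyclise, and BCl3 may cleave the B-ring ethers unselectively. The fallback sets out from 18 and separates the two kinds of cleavage. Dilute HCl in MeOH at rt removes the MOM acetal and the silyl ether to give the 5-O-methyl dihydroflavonol F7. The chelated C5 methyl group is then removed by iodide attack within the magnesium chelate (MgI2·OEt2, THF/PhMe, 60 °C), an aprotic demethylation that spares the alkene, and the fallback comes back to the route at 19.

**Further compounds**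

F1 | step 11 | (2R)-2-[2-(hydroxymethyl)-3,5-dimethoxy-6-(3-methylbut-2-en-1-yl)phenoxy]-2-[3-methoxy-4-(methoxymethoxy)phenyl]ethan-1-ol | OC[C@H](Oc1c(CO)c(OC)cc(OC)c1CC=C(C)C)c1ccc(OCOC)c(OC)c1
F2 | step 11 | (2R)-2-[2-formyl-3,5-dimethoxy-6-(3-methylbut-2-en-1-yl)phenoxy]-2-[3-methoxy-4-(methoxymethoxy)phenyl]acetaldehyde | O=C[C@H](Oc1c(C=O)c(OC)cc(OC)c1CC=C(C)C)c1ccc(OCOC)c(OC)c1
F3 | step 11 | (2R,3S,4S)-5,7-dimethoxy-2-[3-methoxy-4-(methoxymethoxy)phenyl]-8-(3-methylbut-2-en-1-yl)chromane-3,4-diol | COc1cc([C@H]2Oc3c(CC=C(C)C)c(OC)cc(OC)c3[C@H](O)[C@@H]2O)ccc1OCOC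
F4 | step 11 | (2R,3R)-3-hydroxy-5,7-dimethoxy-2-[3-methoxy-4-(methoxymethoxy)phenyl]-8-(3-methylbut-2-en-1-yl)chroman-4-one | COc1cc([C@H]2Oc3c(CC=C(C)C)c(OC)cc(OC)c3C(=O)[C@@H]2O)ccc1OCOC
F5 | step 7 | methyl 2-[3-methoxy-4-(methoxymethoxy)phenyl]-2-(2-tosylhydrazinylidene)acetate | COCOc1ccc(C(=NNS(=O)(=O)c2ccc(C)cc2)C(=O)OC)cc1OC
F6 | step 7 | methyl 2-diazo-2-[3-methoxy-4-(methoxymethoxy)phenyl]acetate | COCOc1ccc(C(=[N+]=[N-])C(=O)OC)cc1OC
F7 | step 12 | (2R,3R)-3-hydroxy-2-(4-hydroxy-3-methoxyphenyl)-5,7-dimethoxy-8-(3-methylbut-2-en-1-yl)chroman-4-one | COc1cc([C@H]2Oc3c(CC=C(C)C)c(OC)cc(OC)c3C(=O)[C@@H]2O)ccc1O
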